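## Retrosynthetic overview

1. The target comes from its hexa-O-benzyl ether by a neutral six-fold hydrogenolysis. The base-labile 2S centre therefore never meets base.
2. Key disconnection is C2–C1' of the flavanone half. It is made by an enantioselective dearomative 1,4-arylation of the simple heteroarene 5,7-bis(benzyloxy)chromone. The γ-pyrone ring loses its aromaticity and C2 is set in the same event.
3. The aryl donor is a flavone-bearing arylboronic acid. It comes from the aryl chloride, which comes from 8-iodo-tri-O-benzylapigenin and [2-(benzyloxy)-5-chlorophenyl]boronic acid (early, achiral biaryl bond).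
4. The chromone comes from 2,4,6-trihydroxyacetophenone, a cheap phloroglucinol-type aromatic, by dibenzylation and enaminone ring closure.
5. Ring order: the three flavone rings arrive intact in apigenin, and the γ-pyrone ring of the chromone is closed in step 2. No ring is closed later; the chromanone ring arises from that pyrone in step 7.

Assumption: the 3'–8'' biaryl axis is not configurationally stable (the SMILES has no axial descriptor), so C2 is the only stereo-element to control.

Ligand used in step 7: (S)-MeO-F12-BIPHEP = (S)-(6,6'-dimethoxybiphenyl-2,2'-diyl)bis[bis(3,4,5-trifluorophenyl)phosphane].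

## Route

Step 1
Reactants: 1 2,4,6-trihydroxyacetophenone
Product: 2 1-[2,4-bis(benzyloxy)-6-hydroxyphenyl]ethan-1-one
Conditions: BnBr (2.1 equiv), K2CO3 (2.2 equiv), DMF, 25 to 50 °C
Reagents that add atoms: benzyl bromide, BrCc1ccccc1
Why: Williamson ether synthesis, in which the hydroxyl that stays hydrogen-bonded to the acetyl carbonyl is the least nucleophilic, so two equivalents of benzyl bromide stop at the dibenzyl ether and leave the OH needed for ring closure.

Step 2
Reactants: 2 1-[2,4-bis(benzyloxy)-6-hydroxyphenyl]ethan-1-one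
Product: 4 5,7-bis(benzyloxy)-4H-chromen-4-one, via enaminone 3 (not isolated)
Conditions: Me2NCH(OMe)2 (2 equiv), toluene, 100 °C; evaporate; AcOH, 100 °C
Reagents that add atoms: N,N-dimethylformamide dimethyl acetal, COC(OC)N(C)C
Why: Enaminone chromone synthesis, in which the methyl ketone condenses with the amide acetal and in acid the free phenol adds to the enaminone β-carbon and expels dimethylamine (addition–elimination), closing the aromatic γ-pyrone ring.

Step 3
Reactants: 5 apigenin (5,7-dihydroxy-2-(4-hydroxyphenyl)-4H-chromen-4-one)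
Product: 6 5,7-bis(benzyloxy)-2-[4-(benzyloxy)phenyl]-4H-chromen-4-one
Conditions: BnBr (4.5 equiv), K2CO3 (6 equiv), n-Bu4NI (cat.), DMF, 80 °C
Reagents that add atoms: benzyl bromide, BrCc1ccccc1
Why: Exhaustive Williamson etherification, where excess reagent, iodide catalysis and heat also cap the chelated 5-OH, and that capping later steers iodination to C8 rather than C6.

Step 4
Reactants: 6 5,7-bis(benzyloxy)-2-[4-(benzyloxy)phenyl]-4H-chromen-4-one
Product: 7 5,7-bis(benzyloxy)-2-[4-(benzyloxy)phenyl]-8-iodo-4H-chromen-4-one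
Conditions: NIS (1.05 equiv), TFA (cat.), CH2Cl2, 0 to 25 °C, dark
Reagents that add atoms: N-iodosuccinimide, O=C1CCC(=O)N1I
Why: Electrophilic aromatic iodination, since in 5,7-dialkoxyflavones C8 (ortho to the 7-ether and the ring oxygen, para to the 5-ether) is the most nucleophilic CH, while the benzyl rings and the pyrone-conjugated 4-benzyloxyphenyl ring are far less activated.

Step 5
Reactants: 7 5,7-bis(benzyloxy)-2-[4-(benzyloxy)phenyl]-8-iodo-4H-chromen-4-one + 8 [2-(benzyloxy)-5-chlorophenyl]boronic acid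
Product: 9 5,7-bis(benzyloxy)-8-[2-(benzyloxy)-5-chlorophenyl]-2-[4-(benzyloxy)phenyl]-4H-chromen-4-one
Conditions: Pd(PPh3)4 (5 mol %), K2CO3 (3 equiv), 8 (1.5 equiv), dioxane/H2O 4:1, 90 °C
Reagents that add atoms: none
Why: Suzuki–Miyaura coupling, in which PPh3-ligated zerovalent palladium inserts only into the C–I bond, so the C–Cl bond is carried through as the later boron handle, and no stereocentre is yet present that the aqueous base could harm.

Step 6
Reactants: 9 5,7-bis(benzyloxy)-8-[2-(benzyloxy)-5-chlorophenyl]-2-[4-(benzyloxy)phenyl]-4H-chromen-4-one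
Product: 10 {4-(benzyloxy)-3-[5,7-bis(benzyloxy)-2-(4-(benzyloxy)phenyl)-4-oxo-4H-chromen-8-yl]phenyl}boronic acid
Conditions: B2(OH)4 (3 equiv), Pd(OAc)2 (2 mol %), XPhos (5 mol %), KOAc (3 equiv), EtOH/THF 1:1, 80 °C; aqueous work-up
Reagents that add atoms: tetrahydroxydiboron, OB(O)B(O)O
Why: Miyaura-type borylation, in which zerovalent palladium with the bulky electron-rich XPhos inserts into the unhindered C–Cl bond, and acetate-assisted transmetalation with tetrahydroxydiboron gives the free boronic acid directly (no pinacol cleavage) while benzyl ethers and the flavone carbonyl stay inert.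

Step 7 (key step)
Reactants: 10 {4-(benzyloxy)-3-[5,7-bis(benzyloxy)-2-(4-(benzyloxy)phenyl)-4-oxo-4H-chromen-8-yl]phenyl}boronic acid + 4 5,7-bis(benzyloxy)-4H-chromen-4-one
Product: 11 (2S)-5,7-bis(benzyloxy)-2-{4-(benzyloxy)-3-[5,7-bis(benzyloxy)-2-(4-(benzyloxy)phenyl)-4-oxo-4H-chromen-8-yl]phenyl}-2,3-dihydro-4H-chromen-4-one
Conditions: [RhCl(C2H4)2]2 (2.5 mol %), (S)-MeO-F12-BIPHEP (5.5 mol %), aq KOH (10 mol %), 4 (2 equiv), CH2Cl2/H2O 10:1, 30 °C
Reagents that add atoms: none
Why: Hayashi–Miyaura asymmetric 1,4-addition used dearomatively, in which the aryl–rhodium species from 10 carbometalates C2=C3 of the aromatic γ-pyrone ring of 4 with the (S)-diphosphine leaving only the Re face of C2 open (the sense in which (S)-BINAP-type ligands give (S)-3-arylcyclohexanones), so C2 is set as S, and water protonates the oxa-π-allyl rhodium enolate under nearly neutral conditions to give the non-aromatic chromanone without retro-oxa-Michael racemisation, the hindered β-aryl flavone enone of 10 being no competing acceptor.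

Step 8
Reactants: 11 (2S)-hexa-O-benzyl ether of the target
Product: 12 (2S)-2,3-dihydroamentoflavone (CNP0147846.1)
Conditions: H2 (1 atm), 10% Pd/C, THF/MeOH 1:1, 25 °C, stopped at full debenzylation
Reagents that add atoms: none
Why: Catalytic hydrogenolysis of six aryl benzyl ethers, which at 1 atm is faster than saturation of the conjugated trisubstituted flavone C2=C3 bond or cleavage of the C2–O bond and, being free of base and strong acid, leaves the 2S centre untouched.

## Compound list

1 | 2,4,6-trihydroxyacetophenone | CC(=O)c1c(O)cc(O)cc1O | starting material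
2 | 1-[2,4-bis(benzyloxy)-6-hydroxyphenyl]ethan-1-one | CC(=O)c1c(O)cc(OCc2ccccc2)cc1OCc1ccccc1 | intermediate
3 | (E)-1-[2,4-bis(benzyloxy)-6-hydroxyphenyl]-3-(dimethylamino)prop-2-en-1-one (enaminone, not isolated) | CN(C)/C=C/C(=O)c1c(O)cc(OCc2ccccc2)cc1OCc1ccccc1 | intermediate
4 | 5,7-bis(benzyloxy)-4H-chromen-4-one | O=c1ccoc2cc(OCc3ccccc3)cc(OCc3ccccc3)c12 | intermediate
5 | apigenin | O=c1cc(-c2ccc(O)cc2)oc2cc(O)cc(O)c12 | starting material
6 | 5,7-bis(benzyloxy)-2-[4-(benzyloxy)phenyl]-4H-chromen-4-one | O=c1cc(-c2ccc(OCc3ccccc3)cc2)oc2cc(OCc3ccccc3)cc(OCc3ccccc3)c12 | intermediate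
7 | 5,7-bis(benzyloxy)-2-[4-(benzyloxy)phenyl]-8-iodo-4H-chromen-4-one | O=c1cc(-c2ccc(OCc3ccccc3)cc2)oc2c(I)c(OCc3ccccc3)cc(OCc3ccccc3)c12 | intermediate
8 | [2-(benzyloxy)-5-chlorophenyl]boronic acid | OB(O)c1cc(Cl)ccc1OCc1ccccc1 | starting material
9 | 5,7-bis(benzyloxy)-8-[2-(benzyloxy)-5-chlorophenyl]-2-[4-(benzyloxy)phenyl]-4H-chromen-4-one | O=c1cc(-c2ccc(OCc3ccccc3)cc2)oc2c(-c3cc(Cl)ccc3OCc3ccccc3)c(OCc3ccccc3)cc(OCc3ccccc3)c12 | intermediate
10 | {4-(benzyloxy)-3-[5,7-bis(benzyloxy)-2-(4-(benzyloxy)phenyl)-4-oxo-4H-chromen-8-yl]phenyl}boronic acid | O=c1cc(-c2ccc(OCc3ccccc3)cc2)oc2c(-c3cc(B(O)O)ccc3OCc3ccccc3)c(OCc3ccccc3)cc(OCc3ccccc3)c12 | intermediate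
11 | (2S)-hexa-O-benzyl-2,3-dihydroamentoflavone | O=C1C[C@@H](c2ccc(OCc3ccccc3)c(-c3c(OCc4ccccc4)cc(OCc4ccccc4)c4c(=O)cc(-c5ccc(OCc6ccccc6)cc5)oc34)c2)Oc2cc(OCc3ccccc3)cc(OCc3ccccc3)c21 | intermediate
12 | (2S)-2,3-dihydroamentoflavone (CNP0147846.1) | O=C1C[C@@H](c2ccc(O)c(-c3c(O)cc(O)c4c(=O)cc(-c5ccc(O)cc5)oc34)c2)Oc2cc(O)cc(O)c21 | target

## Step count and risks

Total step count: 8.
Longest linear sequence: 6 (steps 3 to 8, 5 → 6 → 7 → 9 → 10 → 11 → 12). Steps 1 and 2 form the short second branch.

**Most at risk is step 7.**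
- The 5,7-dialkoxychromone is an electron-rich, sluggish acceptor.
- The valuable boronic acid is the limiting partner and can protodeboronate.
- A second 1,2-addition to the product is possible.
- The sense of induction rests on the cyclohexenone analogy. It must be checked by CD, and the (R)-ligand is taken if it proves opposite.

The fallback gives up the arylation of the heteroarene and builds the chromanone ring by closure. It sets out from iodide 7 and ketone 2 and comes back to the route at 11.
- Iodide 7 is coupled (Pd(PPh3)4, K2CO3, dioxane/H2O, 90 °C) with bought [2-(benzyloxy)-5-formylphenyl]boronic acid (OB(O)c1cc(C=O)ccc1OCc1ccccc1). This gives 4-(benzyloxy)-3-[5,7-bis(benzyloxy)-2-(4-(benzyloxy)phenyl)-4-oxo-4H-chromen-8-yl]benzaldehyde F1.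
- Claisen–Schmidt condensation of this aldehyde with 2 (KOH, EtOH/THF, 25 °C) gives the (E)-2'-hydroxychalcone F2.
- The chalcone is closed by an intramolecular oxa-Michael addition under a quinine- or quinidine-derived bifunctional thiourea of the appropriate hand for the 2S product (toluene, 25 °C). The 2S enantiomer is brought to purity by preparative chiral HPLC, giving 11.

**Second is step 5.** The biaryl carries three ortho oxygen substituents. Slow transmetalation can let deiodination of 7 and protodeboronation of 8 win.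

The fallback moves the coupling to a small ketone and builds the flavone ring afterwards. It sets out from ketone 2 (with 8) and comes back to the route at 9.
- Ketone 2 is iodinated ortho to its free OH (NIS, TFA cat., CH2Cl2) to 1-[4,6-bis(benzyloxy)-2-hydroxy-3-iodophenyl]ethan-1-one F3.
- Coupling with 8 (PdCl2(dppf), K2CO3, dioxane/H2O, 80 °C) gives 1-[4,6-bis(benzyloxy)-3-(2-(benzyloxy)-5-chlorophenyl)-2-hydroxyphenyl]ethan-1-one F4.
- Claisen–Schmidt condensation with bought 4-(benzyloxy)benzaldehyde (KOH, EtOH/THF) gives the (E)-chalcone F5.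
- Oxidative cyclisation through its only free OH (I2 cat., DMSO, 120 °C) gives the 8-arylflavone 9.

**Third is step 8.** Six benzyl groups must leave while the flavone C2=C3 bond and the benzylic C2–O bond stay. Partly deprotected material is also poorly soluble.

The fallback replaces reductive cleavage by Lewis-acid benzyl transfer to a sacrificial arene. It sets out from 11 and comes back to the route at 12, making no new isolated compound (F0). The conditions are BCl3 (12 equiv) and pentamethylbenzene (18 equiv) in CH2Cl2 at −78 °C, followed by a MeOH quench. No hydrogen is present, so no C=C or C–O reduction can occur. The low temperature keeps the C2–O bond from ionising.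

## Further compounds

F1 | step 7 | 4-(benzyloxy)-3-[5,7-bis(benzyloxy)-2-(4-(benzyloxy)phenyl)-4-oxo-4H-chromen-8-yl]benzaldehyde | O=Cc1ccc(OCc2ccccc2)c(-c2c(OCc3ccccc3)cc(OCc3ccccc3)c3c(=O)cc(-c4ccc(OCc5ccccc5)cc4)oc23)c1
F2 | step 7 | (E)-1-[2,4-bis(benzyloxy)-6-hydroxyphenyl]-3-{4-(benzyloxy)-3-[5,7-bis(benzyloxy)-2-(4-(benzyloxy)phenyl)-4-oxo-4H-chromen-8-yl]phenyl}prop-2-en-1-one | O=C(/C=C/c1ccc(OCc2ccccc2)c(-c2c(OCc3ccccc3)cc(OCc3ccccc3)c3c(=O)cc(-c4ccc(OCc5ccccc5)cc4)oc23)c1)c1c(O)cc(OCc2ccccc2)cc1OCc1ccccc1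
F3 | step 5 | 1-[4,6-bis(benzyloxy)-2-hydroxy-3-iodophenyl]ethan-1-one | CC(=O)c1c(O)c(I)c(OCc2ccccc2)cc1OCc1ccccc1
F4 | step 5 | 1-[4,6-bis(benzyloxy)-3-(2-(benzyloxy)-5-chlorophenyl)-2-hydroxyphenyl]ethan-1-one | CC(=O)c1c(O)c(-c2cc(Cl)ccc2OCc2ccccc2)c(OCc2ccccc2)cc1OCc1ccccc1
F5 | step 5 | (E)-1-[4,6-bis(benzyloxy)-3-(2-(benzyloxy)-5-chlorophenyl)-2-hydroxyphenyl]-3-[4-(benzyloxy)phenyl]prop-2-en-1-one | O=C(/C=C/c1ccc(OCc2ccccc2)cc1)c1c(O)c(-c2cc(Cl)ccc2OCc2ccccc2)c(OCc2ccccc2)cc1OCc1ccccc1
F0 | step 8 | none | none
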